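**Retrosynthetic overview**
- Last step: one hydrogenation converts a stilbene C=C into the CH2CH2 bridge and a diaryl ketone C=O into the ArCH2Ar link.
- The OH/OMe difference on ring B comes from ketone-directed cleavage of one of two equivalent ortho methoxy groups with BCl3. The same operation frees the ring C phenol.
- The ring B–C(=O) bond comes from a 4-lithio-3,5-dimethoxyaryl species and 4-(benzyloxy)benzonitrile.
- Key disconnection: the central C=C is split into two aldehyde carbons. Hydrazine turns 3-methoxybenzaldehyde into a benzyl-anion equivalent, which attacks 4-bromo-3,5-dimethoxybenzaldehyde under ruthenium catalysis.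
- No ring is formed. Rings A (3-methoxyphenyl), B (central) and C (4-hydroxyphenyl) are all bought as benzene derivatives.

Assumption: IN0509 has no stereocentre and is achiral, so no enantiocontrol is needed. The alkene geometry and the one transient carbinol centre on the way are both erased in the last step.

**Step 1**
Reactants: 1 3-methoxybenzaldehyde + 2 4-bromo-3,5-dimethoxybenzaldehyde
Product: 4 2-bromo-1,3-dimethoxy-5-[(E)-2-(3-methoxyphenyl)ethenyl]benzene, via hydrazone 3 (not isolated)
Conditions: a) 1 (1.3 equiv), N2H4·H2O (1.3 equiv), THF, rt, 1 h, then Na2SO4; b) 2 (1.0 equiv), [RuCl2(p-cymene)]2 (1.5 mol %), dmpe (3 mol %), KOtBu (25 mol %), CsF (1 equiv), THF, 45 °C, 24 h, under argon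
Reagents that add atoms: none
Why: Carbonyl reductive cross-olefination through hydrazone umpolung, in which the N-unsubstituted hydrazone 3, bound to divalent ruthenium, reacts at carbon as a 3-methoxybenzyl carbanion equivalent and adds to the C=O of the more electrophilic, non-enolisable aldehyde 2 through a six-membered transition state, so that two natively electrophilic aldehyde carbons are joined; base-triggered loss of N2 from the diazene adduct then leaves a benzylic carbanion beta to the oxido group, which is expelled (E1cB) to give mainly the E-alkene, whose geometry is irrelevant because it is hydrogenated in step 4, and the aryl bromide and aryl ethers are inert to this catalyst at 45 °C.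

**Step 2**
Reactants: 4 2-bromo-1,3-dimethoxy-5-[(E)-2-(3-methoxyphenyl)ethenyl]benzene + 5 4-(benzyloxy)benzonitrile
Product: 8 [4-(benzyloxy)phenyl]{2,6-dimethoxy-4-[(E)-2-(3-methoxyphenyl)ethenyl]phenyl}methanone, via aryllithium 6 (not isolated), via lithium ketimide 7 (not isolated)
Conditions: n-BuLi (1.05 equiv), THF, −78 °C, 20 min; 5 (1.2 equiv), −78 °C → rt; then 2 M aq HCl, THF, 60 °C
Reagents that add atoms: water, O
Why: Bromine–lithium exchange at −78 °C is far faster than carbolithiation of the stilbene and gives aryllithium 6, stabilised by its two flanking methoxy groups, which adds only once to nitrile 5 because lithium ketimide 7 is inert to a second addition (organolithium–nitrile ketone synthesis), and warm dilute acid hydrolyses the hindered ketimine to 8 without touching the benzyl ether or the alkene.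

**Step 3**
Reactants: 8 [4-(benzyloxy)phenyl]{2,6-dimethoxy-4-[(E)-2-(3-methoxyphenyl)ethenyl]phenyl}methanone
Product: 10 (4-hydroxyphenyl){2-hydroxy-6-methoxy-4-[(E)-2-(3-methoxyphenyl)ethenyl]phenyl}methanone, via boron aryloxide 9 (not isolated)
Conditions: BCl3 (3 equiv), C6HMe5 (3 equiv), CH2Cl2, −78 → 0 °C; then H2O
Reagents that add atoms: none
Why: Chelation-directed aryl methyl ether cleavage, in which BCl3 binds the ketone oxygen and one ortho methoxy group in a six-membered chelate and chloride removes only that methyl group, after which the carbonyl is tied up in the boron chelate so that the second ortho methoxy group and the unassisted ring A methoxy group survive at or below 0 °C (this desymmetrises ring B), while BCl3 together with pentamethylbenzene as cation scavenger removes the benzyl group at −78 °C without C-benzylation.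

**Step 4**
Reactants: 10 (4-hydroxyphenyl){2-hydroxy-6-methoxy-4-[(E)-2-(3-methoxyphenyl)ethenyl]phenyl}methanone
Product: 13 2-[(4-hydroxyphenyl)methyl]-3-methoxy-5-[2-(3-methoxyphenyl)ethyl]phenol (IN0509), via saturated ketone 11 (not isolated), via benzhydrol 12 (not isolated)
Conditions: H2 (5 bar), 10% Pd/C, AcOH, cat. conc. HCl, 50 °C
Reagents that add atoms: none
Why: Catalytic hydrogenation combined with benzylic hydrogenolysis, in which Pd/C first saturates the stilbene (11), then reduces the acid-activated diaryl ketone to racemic benzhydrol 12, which ionises very easily to a benzhydryl cation stabilised by the ortho and para hydroxy groups (quinone methide) and is hydrogenolysed to the CH2 group, so its stereocentre vanishes and the achiral target results, while phenols and aryl methyl ethers are untouched.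

**Compound list**
1 | 3-methoxybenzaldehyde | COc1cccc(C=O)c1 | starting material
2 | 4-bromo-3,5-dimethoxybenzaldehyde | COc1cc(C=O)cc(OC)c1Br | starting material
3 | (E)-(3-methoxybenzylidene)hydrazine (hydrazone of 1; not isolated) | COc1cccc(/C=N/N)c1 | intermediate
4 | 2-bromo-1,3-dimethoxy-5-[(E)-2-(3-methoxyphenyl)ethenyl]benzene | COc1cccc(/C=C/c2cc(OC)c(Br)c(OC)c2)c1 | intermediate
5 | 4-(benzyloxy)benzonitrile | N#Cc1ccc(OCc2ccccc2)cc1 | starting material
6 | {2,6-dimethoxy-4-[(E)-2-(3-methoxyphenyl)ethenyl]phenyl}lithium (not isolated) | COc1cccc(/C=C/c2cc(OC)c([Li])c(OC)c2)c1 | intermediate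
7 | N-lithio ketimine from 6 and 5 (not isolated) | COc1cccc(/C=C/c2cc(OC)c(C(=N[Li])c3ccc(OCc4ccccc4)cc3)c(OC)c2)c1 | intermediate
8 | [4-(benzyloxy)phenyl]{2,6-dimethoxy-4-[(E)-2-(3-methoxyphenyl)ethenyl]phenyl}methanone | COc1cccc(/C=C/c2cc(OC)c(C(=O)c3ccc(OCc4ccccc4)cc3)c(OC)c2)c1 | intermediate
9 | bis(O-dichloroboryl) derivative of 10, ring B boron chelated to the ketone (not isolated) | COc1cccc(/C=C/c2cc(OB(Cl)Cl)c(C(=O)c3ccc(OB(Cl)Cl)cc3)c(OC)c2)c1 | intermediate
10 | (4-hydroxyphenyl){2-hydroxy-6-methoxy-4-[(E)-2-(3-methoxyphenyl)ethenyl]phenyl}methanone | COc1cccc(/C=C/c2cc(O)c(C(=O)c3ccc(O)cc3)c(OC)c2)c1 | intermediate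
11 | (4-hydroxyphenyl){2-hydroxy-6-methoxy-4-[2-(3-methoxyphenyl)ethyl]phenyl}methanone (not isolated) | COc1cccc(CCc2cc(O)c(C(=O)c3ccc(O)cc3)c(OC)c2)c1 | intermediate
12 | 2-[hydroxy(4-hydroxyphenyl)methyl]-3-methoxy-5-[2-(3-methoxyphenyl)ethyl]phenol (racemic; not isolated) | COc1cccc(CCc2cc(O)c(C(O)c3ccc(O)cc3)c(OC)c2)c1 | intermediate
13 | 2-[(4-hydroxyphenyl)methyl]-3-methoxy-5-[2-(3-methoxyphenyl)ethyl]phenol (IN0509; achiral) | COc1cccc(CCc2cc(O)c(Cc3ccc(O)cc3)c(OC)c2)c1 | target

**Total step count:** 4. **Longest linear sequence:** 4.

**Steps most likely to fail**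

Step 1 is the riskiest.
- Failure modes: azine formation between 3 and 2, Wolff–Kishner reduction of 3, hydrazone exchange leading to homocoupled stilbenes, or a stop at the alcohol stage.
- The fallback sets out from hydrazone 3 (with aldehyde 2) and comes back at 4. It separates C–C bond formation from the elimination.
- The hydrazone addition is run in its carbonyl-addition regime: [RuCl2(p-cymene)]2, dmpe, K3PO4 as the only base, CsF, THF, 45 °C. Here the carbanion left after N2 loss is protonated instead of eliminating.
- The racemic carbinol 1-(4-bromo-3,5-dimethoxyphenyl)-2-(3-methoxyphenyl)ethan-1-ol F1 is isolated. It is then dehydrated in a separate acid-catalysed elimination (cat. p-TsOH, toluene, reflux, water separator) to give 4.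

Step 2 is the third risk.
- Failure modes: the hindered aryllithium 6 may add slowly to the electron-rich nitrile, so that butylation by the bromobutane in the flask competes. The hindered ketimine may also resist hydrolysis.
- The fallback sets out from 4 and comes back at 8. It changes the oxidation level of the electrophile.
- Compound 6 is made as before and quenched at −78 °C with the much more reactive, commercial 4-(benzyloxy)benzaldehyde F2, followed by a water quench.
- This gives the racemic carbinol [4-(benzyloxy)phenyl]{2,6-dimethoxy-4-[(E)-2-(3-methoxyphenyl)ethenyl]phenyl}methanol F3.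
- This doubly benzylic alcohol is oxidised with MnO2 (CH2Cl2, rt) to ketone 8.

Step 4 is the second risk.
- Failure mode: the electron-rich, hydrogen-bonded, di-ortho-substituted ketone may survive the hydrogenation, which would then stop at 11.
- The fallback sets out from 10 and comes back at 13. It replaces surface hydrogenolysis by ionic hydride transfer.
- Compound 10 is hydrogenated under neutral conditions (H2 1 atm, 10% Pd/C, EtOAc, rt) and 11 is isolated.
- Compound 11 is then treated with Et3SiH (3 equiv) in TFA/CH2Cl2 (0 °C → rt). The silane delivers hydride first to the protonated ketone and then to the stabilised cation derived from 12, giving 13.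

**Further compounds**
F1 | step 1 | 1-(4-bromo-3,5-dimethoxyphenyl)-2-(3-methoxyphenyl)ethan-1-ol (racemic) | COc1cccc(CC(O)c2cc(OC)c(Br)c(OC)c2)c1
F2 | step 2 | 4-(benzyloxy)benzaldehyde (commercial reagent of the fallback) | O=Cc1ccc(OCc2ccccc2)cc1
F3 | step 2 | [4-(benzyloxy)phenyl]{2,6-dimethoxy-4-[(E)-2-(3-methoxyphenyl)ethenyl]phenyl}methanol (racemic) | COc1cccc(/C=C/c2cc(OC)c(C(O)c3ccc(OCc4ccccc4)cc3)c(OC)c2)c1
F0 | step 4 | none | none
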